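The readings were generated by integration for an exercise, noise included.

At 3.00 h, theta stands at 20.5% left-handed product and zeta, with more free catalyst, at 25.0%. Both curves have flattened with much substrate unused, so partner is taken here as the limiting reagent, with a second, catalyst-free loss.

| flask | left-handed substrate | right-handed substrate | partner | protic impurity | free catalyst | remark |
|---|---|---|---|---|---|---|
| theta | 0.062 M | 0.062 M | 1.2 equiv | 6.2 mM | 5.3 mol% | run made earlier |
| zeta | 0.062 M | 0.062 M | 1.2 equiv | 6.2 mM | 8.4 mol% | run made earlier |
| flask | 0.062 M | 0.062 M | 1.20 equiv | 6.20 mM | 3.8 mol% |  |

| run | time / h | left-handed product / % | left-handed substrate / % |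
|---|---|---|---|
| theta | 0.250 | 4.8 | 43.7 |
| theta | 0.417 | 7.5 | 40.1 |
| theta | 0.833 | 12.7 | 36.6 |
| theta | 1.50 | 17.3 | 32.2 |
| theta | 3.00 | 20.5 | 28.2 |
| zeta | 0.250 | 7.4 | 42.6 |
| zeta | 0.833 | 16.5 | 32.0 |
| zeta | 1.33 | 20.9 | 29.4 |
| zeta | 2.00 | 23.6 | 26.9 |
| zeta | 3.00 | 25.0 | 23.0 |

(scatter of a reading: 1 percentage point)

1. apparent order in partner when 10% of the left-handed substrate and right-handed substrate together are converted (percent change of the rate of making left-handed product for one percent more partner charged)
2. apparent order in free catalyst when 10% of the left-handed substrate and right-handed substrate together are converted (percent change of the rate of making left-handed product for one percent more free catalyst charged)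
3. factor on the rate of making left-handed product when 10% of the left-handed substrate and right-handed substrate together are converted if partner is charged twice over

- free catalyst is single-handed; left-handed substrate and right-handed substrate are mirror images of each other, charged as a racemate, each of them at the stated concentration
- what is bound to the catalyst counts as converted
- no earlier run changes the charge of partner; that part of a forecast is a guess

The reckoning below is my own and assumes that rate goes as [partner] times the free catalyst charged, at a fixed conversion.

1. Main step alone. The scale starts from this case: order 1 in partner, order 1 in free catalyst, and factor 2 on doubling.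

2. Fixed spending added. The new flask charges 74.4 mM partner. If protic impurity takes one partner each, and the conversion to the mark, 10% of both substrates together, takes 12.4 mM, then 18.6 mM is taken as gone at the mark and held fixed when the charge of partner changes. The order in partner becomes 1.33 and the factor 2.33. Bound substrate is counted as spent here, which overstates the sum.

3. Self-loss added. Self-loss and product formation both go as [partner], so their ratio is taken to vary inversely with catalyst and not with [partner]. Each run's final product then scales as one over one plus this ratio, and any right-handed share cancels. The two end readings, both still rising, are taken as final and give 0.952 for theta, a rough reading given the scatter. The new flask, at its loading, gets 1.33: the waste ratio, partner lost on its own per partner turned into product.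

4. Sum. Self-loss to the mark is reckoned at 16.5 mM, so the total spent is reckoned at 35.1 mM. The order in partner is 1.89, the factor 2.89, and the order in free catalyst 1.42.

The forecast gave 0.6 in partner, 1 in free catalyst and a factor of 1.5, saying of partner “its order is a guess”, and these numbers differ from my reckoning.

    partner + protic impurity → quenched reagent (k = 4.80 M⁻¹ min⁻¹)
    partner + catalyst intermediate B → free catalyst + right-handed product (k = 2.30 M⁻¹ min⁻¹)
    free catalyst + left-handed substrate ⇌ catalyst intermediate A (K = 18.0 M⁻¹, k = 1000 M⁻¹ min⁻¹)
    partner → decomposed reagent (k = 0.00630 min⁻¹)
    partner + catalyst intermediate A → free catalyst + left-handed product (k = 4.80 M⁻¹ min⁻¹)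
    free catalyst + right-handed substrate ⇌ catalyst intermediate B (K = 9.80 M⁻¹, k = 150 M⁻¹ min⁻¹)

The new flask gives order 1.7 in partner, order 1.3 in free catalyst and factor 2.65. It reaches the mark at 0.578 h, with left-handed product forming at 0.0114 M h⁻¹. At 30.0 h, with partner at 0%, the waste ratio of 1.33 meets 0.0371 M decomposed reagent, which is 1.19 per unit of left-handed and right-handed product together.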